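**Plan**
Numbering: ring A = C1–C5/C10 (gem-dimethyl on C4), ring B = C5–C10 (methyls on C8 and C10), chain C11–C18 on C9 (C18 = CO2H). Cuts, in order: C18 acid ← CH2OH; C14–C15 (alkenyl–alkenyl); C9–C11 (enol triflate + alkylzinc); C5–H (hydrogenation); C1–C10 (ring A); C4–C3 and C4–CH3 (tether built on the arene).
Enabling feature: C9 of ring B lies between the methyl-bearing C8 and C10 and ends as an sp2 carbon, so ring B can start as a 2,6-dimethylphenol with its oxygen on C9. C10 is ortho to that oxygen and already carries its methyl, so C-alkylation there by a chain on the meta carbon C5 must stop at a cyclohexa-2,4-dienone.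
Forward: 2-bromo-1,3-dimethylbenzene becomes the phenol with the C4–C1 iodoalkyl tether; dearomatising closure of ring A creates quaternary C10 and frees the C9 carbonyl; hydrogenation sets the trans fusion; the C9 enol triflate fixes C8=C9 and takes the chain in two Negishi-type couplings.
Stereochemistry: C10 from the chiral ammonium cation in the ring closure; C5 from hydrogenation anti to the C10 methyl; C17 from methyl (S)-3-hydroxy-2-methylpropanoate; 13E from syn-carboalumination and 15E from Takai olefination, both retained in the coupling.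

Key step: step 7

Assumption: the sense of induction of the chiral ammonium cation in step 7 cannot be derived from precedent; the route is written for the catalyst antipode that gives (S)-12 (both antipodes are commercial).

Step 1
Reactants: 1 2-bromo-1,3-dimethylbenzene
Product: 2 1-(3-bromo-2,4-dimethylphenyl)ethan-1-one
Conditions: AcCl, AlCl3, CH2Cl2, 0 °C to rt
Reagents that add atoms: acetyl chloride, CC(=O)Cl
Why: Friedel–Crafts acylation should go to the only position that is ortho to one methyl and para to the other (meta to Br), which places the future C4 on the future C5.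

Step 2
Reactants: 2 1-(3-bromo-2,4-dimethylphenyl)ethan-1-one
Product: 3 2-(3-bromo-2,4-dimethylphenyl)propan-2-ol
Conditions: MeMgBr, THF, 0 °C
Reagents that add atoms: methylmagnesium bromide, C[Mg]Br
Why: Grignard 1,2-addition to the aryl methyl ketone gives the tertiary benzylic alcohol that carries both methyl groups of C4; the aryl bromide is inert under these conditions.

Step 3
Reactants: 3 2-(3-bromo-2,4-dimethylphenyl)propan-2-ol
Product: 4 2-bromo-1,3-dimethyl-4-(2-methylpent-4-en-2-yl)benzene
Conditions: allylSiMe3, BF3·OEt2, CH2Cl2, 0 °C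
Reagents that add atoms: allyltrimethylsilane, C=CC[Si](C)(C)C
Why: Hosomi–Sakurai-type allylation, in which BF3 ionises the tertiary benzylic alcohol to a cumyl-type cation that the allylsilane traps, builds quaternary C4 and the chain C3–C1; the bromine-deactivated ring should not self-alkylate.

Step 4
Reactants: 4 2-bromo-1,3-dimethyl-4-(2-methylpent-4-en-2-yl)benzene
Product: 7 2,6-dimethyl-3-(2-methylpent-4-en-2-yl)phenol, via aryllithium 5 (not isolated), via dimethyl arylboronate 6 (not isolated)
Conditions: n-BuLi, THF, −78 °C; B(OMe)3, −78 °C to rt; then H2O2, aq. NaOH, 0 °C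
Reagents that add atoms: hydrogen peroxide, OO
Why: Bromine–lithium exchange, borylation and oxidative C–B to C–O migration turn the bromide between the two methyl groups into the phenol oxygen on C9, leaving the terminal alkene untouched.

Step 5
Reactants: 7 2,6-dimethyl-3-(2-methylpent-4-en-2-yl)phenol
Product: 9 3-(5-hydroxy-2-methylpentan-2-yl)-2,6-dimethylphenol, via bis-borane adduct 8 (not isolated)
Conditions: 9-BBN (2.2 equiv), THF, 0 °C to rt; then aq. NaOH, H2O2, 0 °C to rt
Reagents that add atoms: hydrogen peroxide, OO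
Why: Anti-Markovnikov hydroboration–oxidation of the monosubstituted alkene puts the hydroxyl on terminal C1; the phenol only consumes one equivalent of borane and is released again on oxidative work-up.

Step 6
Reactants: 9 3-(5-hydroxy-2-methylpentan-2-yl)-2,6-dimethylphenol
Product: 10 3-(5-iodo-2-methylpentan-2-yl)-2,6-dimethylphenol
Conditions: PPh3, I2, imidazole (premixed), CH2Cl2, 0 °C, dark
Reagents that add atoms: iodine, II
Why: Appel iodination should convert only the primary alcohol, since the hindered phenol does not react with the iodophosphonium salt.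

Step 7
Reactants: 10 3-(5-iodo-2-methylpentan-2-yl)-2,6-dimethylphenol
Product: 12 (S)-2,5,5,8a-tetramethyl-6,7,8,8a-tetrahydronaphthalen-1(5H)-one, via ammonium phenolate 11 (not isolated)
Conditions: 4,4-dibutyl-2,6-bis(3,4,5-trifluorophenyl)-4,5-dihydro-3H-dinaphtho[2,1-c:1',2'-e]azepinium bromide (5 mol%, the antipode that gives (S)-12), CsOH·H2O (powder), toluene (0.01 M, degassed), −20 °C to rt, dark
Reagents that add atoms: none
Why: Proposed new method: the phenolate of 10, taken into toluene as a contact ion pair with the chiral quaternary ammonium cation (11), should displace the tethered primary iodide through its ortho carbon C10 in an intramolecular SN2 reaction, and because C10 already carries a methyl group the product is a 6,6-disubstituted cyclohexa-2,4-dienone that cannot tautomerise back to a phenol. The closest known reaction types are the racemic ortho-C-alkylation of alkali 2,6-dimethylphenolates in non-polar solvents to 6-alkyl-2,6-dimethylcyclohexa-2,4-dienones, intramolecular phenolate C-alkylations that give fused dienones, and alkylative dearomatisations of phenols and naphthols under chiral phase-transfer catalysis. Ring A closes in a 6-exo-tet mode with the C9–C10 enolate unit exocyclic to the new ring, helped by the gem-dimethyl effect of C4. The only new stereocentre, C10, is set by the chiral cation, which sits at the phenolate oxygen next to C10 and should let the tether fold over one face of the ring only. The step needs C- over O-alkylation, C10 over C6, and ring closure over intermolecular alkylation: O-alkylation would need an impossible meta-bridged eight-membered ring, attack at the unsubstituted para carbon C6 is disfavoured in a tight ion pair in toluene because the charge and the cation that assists iodide departure stay at the O–C9–C10 end, and high dilution suppresses oligomers. The C8 methyl and the fully substituted C5 should keep the dienone from Diels–Alder dimerisation.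

Step 8
Reactants: 12 (S)-2,5,5,8a-tetramethyl-6,7,8,8a-tetrahydronaphthalen-1(5H)-one
Product: 13 (4aS,8aS)-2,5,5,8a-tetramethyloctahydronaphthalen-1(2H)-one (C2 epimer mixture)
Conditions: H2 (3 atm), 10% Pd/C, EtOAc, rt
Reagents that add atoms: none
Why: Catalytic hydrogenation should saturate the conjugated C7=C8 bond first and then the C5=C6 bond from the face anti to the axial C10 methyl, as 4,4,10-trimethyl-Δ5-octalins do, giving the trans ring fusion at C5; the C8 centre is a mixture that step 9 erases.

Step 9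
Reactants: 13 (4aS,8aS)-2,5,5,8a-tetramethyloctahydronaphthalen-1(2H)-one (C2 epimer mixture)
Product: 15 (4aS,8aS)-2,5,5,8a-tetramethyl-3,4,4a,5,6,7,8,8a-octahydronaphthalen-1-yl trifluoromethanesulfonate, via potassium enolate 14 (not isolated)
Conditions: KHMDS, THF, −78 to 0 °C; PhNTf2, −78 °C to rt
Reagents that add atoms: N-phenylbis(trifluoromethanesulfonimide), O=S(=O)(N(c1ccccc1)S(=O)(=O)C(F)(F)F)C(F)(F)F
Why: C10 is quaternary, so the ketone can enolise only toward C8, and O-triflation of that enolate (as with 2,2,6-trimethylcyclohexanone) fixes the tetrasubstituted C8=C9 bond and makes C9 a coupling site.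

Step 10
Reactants: 15 (4aS,8aS)-2,5,5,8a-tetramethyl-3,4,4a,5,6,7,8,8a-octahydronaphthalen-1-yl trifluoromethanesulfonate; 16 (4-bromobut-1-yn-1-yl)trimethylsilane
Product: 18 trimethyl{4-[(4aS,8aS)-2,5,5,8a-tetramethyl-3,4,4a,5,6,7,8,8a-octahydronaphthalen-1-yl]but-1-yn-1-yl}silane, via alkylzinc bromide 17 (not isolated)
Conditions: 16, Zn dust, LiCl, THF, 50 °C; then 15, Pd(OAc)2 (4 mol%), SPhos (8 mol%), THF/NMP, 60 °C
Reagents that add atoms: none
Why: Negishi sp2–sp3 coupling of the enol triflate with the primary alkylzinc made by zinc insertion should form C9–C11 without moving the C8=C9 bond; a bulky biaryl phosphine is chosen because of the neighbouring quaternary C10.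

Step 11
Reactants: 18 trimethyl{4-[(4aS,8aS)-2,5,5,8a-tetramethyl-3,4,4a,5,6,7,8,8a-octahydronaphthalen-1-yl]but-1-yn-1-yl}silane
Product: 19 (4aS,8aS)-1-(but-3-yn-1-yl)-2,5,5,8a-tetramethyl-3,4,4a,5,6,7,8,8a-octahydronaphthalene
Conditions: K2CO3, MeOH/THF, rt
Reagents that add atoms: none
Why: Base-mediated methanolysis of the alkynyl C–Si bond frees the terminal alkyne; the hydrocarbon has no other base-sensitive site.

Step 12
Reactants: 20 methyl (S)-3-hydroxy-2-methylpropanoate
Product: 21 methyl (S)-3-[(tert-butyldimethylsilyl)oxy]-2-methylpropanoate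
Conditions: TBSCl, imidazole, CH2Cl2, 0 °C to rt
Reagents that add atoms: tert-butyldimethylsilyl chloride, CC(C)(C)[Si](C)(C)Cl
Why: Standard silylation of the primary alcohol, which will later become C18; the α-stereocentre is not affected by imidazole.

Step 13
Reactants: 21 methyl (S)-3-[(tert-butyldimethylsilyl)oxy]-2-methylpropanoate
Product: 22 (S)-3-[(tert-butyldimethylsilyl)oxy]-2-methylpropanal
Conditions: DIBAL-H (1.05 equiv), CH2Cl2, −78 °C; aq. potassium sodium tartrate; used at once
Reagents that add atoms: none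
Why: Partial ester reduction at −78 °C should stop at the aluminium hemiacetal, which releases the aldehyde on work-up; the α-stereocentre is kept if the aldehyde is handled cold and used directly.

Step 14
Reactants: 22 (S)-3-[(tert-butyldimethylsilyl)oxy]-2-methylpropanal
Product: 23 (R,E)-tert-butyl[(4-iodo-2-methylbut-3-en-1-yl)oxy]dimethylsilane
Conditions: CrCl2, CHI3, THF, 0 °C, dark
Reagents that add atoms: iodoform, IC(I)I
Why: Takai olefination should give the (E)-vinyl iodide (C15=C16) without epimerising the neighbouring centre, whose descriptor changes from S to R only because the CIP priorities change.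

Step 15
Reactants: 19 (4aS,8aS)-1-(but-3-yn-1-yl)-2,5,5,8a-tetramethyl-3,4,4a,5,6,7,8,8a-octahydronaphthalene; 23 (R,E)-tert-butyl[(4-iodo-2-methylbut-3-en-1-yl)oxy]dimethylsilane
Product: 25 tert-butyl{[(2R,3E,5E)-2,6-dimethyl-8-[(4aS,8aS)-2,5,5,8a-tetramethyl-3,4,4a,5,6,7,8,8a-octahydronaphthalen-1-yl]octa-3,5-dien-1-yl]oxy}dimethylsilane, via alkenylalane 24 (not isolated)
Conditions: Me3Al, Cp2ZrCl2 (0.25 equiv), CH2Cl2, 0 °C to rt; volatiles removed; then 23, Pd(PPh3)4 (5 mol%), ZnCl2 (0.2 equiv), THF, rt
Reagents that add atoms: trimethylaluminium, C[Al](C)C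
Why: Zirconium-catalysed carboalumination adds Me and Al syn across the terminal alkyne with Al at the terminus (13E), and the Pd-catalysed Negishi-type coupling with the (E)-vinyl iodide proceeds with retention at both sp2 carbons to give the 13E,15E-diene; the ring alkene and silyl ether are inert.

Step 16
Reactants: 25 tert-butyl{[(2R,3E,5E)-2,6-dimethyl-8-[(4aS,8aS)-2,5,5,8a-tetramethyl-3,4,4a,5,6,7,8,8a-octahydronaphthalen-1-yl]octa-3,5-dien-1-yl]oxy}dimethylsilane
Product: 26 (2R,3E,5E)-2,6-dimethyl-8-[(4aS,8aS)-2,5,5,8a-tetramethyl-3,4,4a,5,6,7,8,8a-octahydronaphthalen-1-yl]octa-3,5-dien-1-ol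
Conditions: TBAF, THF, 0 °C to rt
Reagents that add atoms: none
Why: Fluoride cleaves the Si–O bond; the molecule has no acidic C–H at this stage, so C17 is safe.

Step 17
Reactants: 26 (2R,3E,5E)-2,6-dimethyl-8-[(4aS,8aS)-2,5,5,8a-tetramethyl-3,4,4a,5,6,7,8,8a-octahydronaphthalen-1-yl]octa-3,5-dien-1-ol
Product: 28 (2R,3E,5E)-2,6-dimethyl-8-[(4aS,8aS)-2,5,5,8a-tetramethyl-3,4,4a,5,6,7,8,8a-octahydronaphthalen-1-yl]octa-3,5-dienoic acid, via aldehyde 27 (not isolated)
Conditions: TEMPO (0.2 equiv), PhI(OAc)2 (2.2 equiv), MeCN/pH 7 phosphate buffer, 0 °C to rt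
Reagents that add atoms: water, O
Why: Oxoammonium oxidation in aqueous acetonitrile takes the primary alcohol through the aldehyde hydrate to the acid under near-neutral conditions, which should avoid epimerisation at C17 and migration of the β,γ-double bond into conjugation, and it does not attack the alkenes.

**Compound list**
1 | 2-bromo-1,3-dimethylbenzene | Cc1cccc(C)c1Br | starting material
2 | 1-(3-bromo-2,4-dimethylphenyl)ethan-1-one | CC(=O)c1ccc(C)c(Br)c1C | intermediate
3 | 2-(3-bromo-2,4-dimethylphenyl)propan-2-ol | CC(C)(O)c1ccc(C)c(Br)c1C | intermediate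
4 | 2-bromo-1,3-dimethyl-4-(2-methylpent-4-en-2-yl)benzene | C=CCC(C)(C)c1ccc(C)c(Br)c1C | intermediate
5 | [2,6-dimethyl-3-(2-methylpent-4-en-2-yl)phenyl]lithium (formed in the flask) | [Li]c1c(C)ccc(C(C)(C)CC=C)c1C | intermediate
6 | dimethyl [2,6-dimethyl-3-(2-methylpent-4-en-2-yl)phenyl]boronate (formed in the flask) | COB(OC)c1c(C)ccc(C(C)(C)CC=C)c1C | intermediate
7 | 2,6-dimethyl-3-(2-methylpent-4-en-2-yl)phenol | C=CCC(C)(C)c1ccc(C)c(O)c1C | intermediate
8 | O,C-bis(9-borabicyclo[3.3.1]nonan-9-yl) adduct of 7 (formed in the flask) | Cc1ccc(C(C)(C)CCCB2C3CCCC2CCC3)c(C)c1OB1C2CCCC1CCC2 | intermediate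
9 | 3-(5-hydroxy-2-methylpentan-2-yl)-2,6-dimethylphenol | OCCCC(C)(C)c1ccc(C)c(O)c1C | intermediate
10 | 3-(5-iodo-2-methylpentan-2-yl)-2,6-dimethylphenol | ICCCC(C)(C)c1ccc(C)c(O)c1C | intermediate
11 | phenolate of 10, ion-paired with the chiral ammonium cation (anion shown; formed in the flask) | [O-]c1c(C)ccc(C(C)(C)CCCI)c1C | intermediate
12 | (S)-2,5,5,8a-tetramethyl-6,7,8,8a-tetrahydronaphthalen-1(5H)-one | CC1=CC=C2C(C)(C)CCC[C@]2(C)C1=O | intermediate
13 | (4aS,8aS)-2,5,5,8a-tetramethyloctahydronaphthalen-1(2H)-one (C2 epimer mixture) | CC1C(=O)[C@@]2(C)CCCC(C)(C)[C@@H]2CC1 | intermediate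
14 | potassium enolate of 13 (formed in the flask) | CC1=C([O-])[C@@]2(C)CCCC(C)(C)[C@@H]2CC1.[K+] | intermediate
15 | (4aS,8aS)-2,5,5,8a-tetramethyl-3,4,4a,5,6,7,8,8a-octahydronaphthalen-1-yl trifluoromethanesulfonate | CC1=C(OS(=O)(=O)C(F)(F)F)[C@@]2(C)CCCC(C)(C)[C@@H]2CC1 | intermediate
16 | (4-bromobut-1-yn-1-yl)trimethylsilane | C[Si](C)(C)C#CCCBr | starting material
17 | [4-(trimethylsilyl)but-3-yn-1-yl]zinc bromide (formed in the flask) | C[Si](C)(C)C#CCC[Zn]Br | intermediate
18 | trimethyl{4-[(4aS,8aS)-2,5,5,8a-tetramethyl-3,4,4a,5,6,7,8,8a-octahydronaphthalen-1-yl]but-1-yn-1-yl}silane | CC1=C(CCC#C[Si](C)(C)C)[C@@]2(C)CCCC(C)(C)[C@@H]2CC1 | intermediate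
19 | (4aS,8aS)-1-(but-3-yn-1-yl)-2,5,5,8a-tetramethyl-3,4,4a,5,6,7,8,8a-octahydronaphthalene | CC1=C(CCC#C)[C@@]2(C)CCCC(C)(C)[C@@H]2CC1 | intermediate
20 | methyl (S)-3-hydroxy-2-methylpropanoate | COC(=O)[C@@H](C)CO | starting material
21 | methyl (S)-3-[(tert-butyldimethylsilyl)oxy]-2-methylpropanoate | COC(=O)[C@@H](C)CO[Si](C)(C)C(C)(C)C | intermediate
22 | (S)-3-[(tert-butyldimethylsilyl)oxy]-2-methylpropanal | O=C[C@@H](C)CO[Si](C)(C)C(C)(C)C | intermediate
23 | (R,E)-tert-butyl[(4-iodo-2-methylbut-3-en-1-yl)oxy]dimethylsilane | I/C=C/[C@@H](C)CO[Si](C)(C)C(C)(C)C | intermediate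
24 | (E)-alkenyl(dimethyl)alane from 19 (formed in the flask) | CC1=C(CC/C(C)=C/[Al](C)C)[C@@]2(C)CCCC(C)(C)[C@@H]2CC1 | intermediate
25 | tert-butyl{[(2R,3E,5E)-2,6-dimethyl-8-[(4aS,8aS)-2,5,5,8a-tetramethyl-3,4,4a,5,6,7,8,8a-octahydronaphthalen-1-yl]octa-3,5-dien-1-yl]oxy}dimethylsilane | CC1=C(CC/C(C)=C/C=C/[C@@H](C)CO[Si](C)(C)C(C)(C)C)[C@@]2(C)CCCC(C)(C)[C@@H]2CC1 | intermediate
26 | (2R,3E,5E)-2,6-dimethyl-8-[(4aS,8aS)-2,5,5,8a-tetramethyl-3,4,4a,5,6,7,8,8a-octahydronaphthalen-1-yl]octa-3,5-dien-1-ol | CC1=C(CC/C(C)=C/C=C/[C@@H](C)CO)[C@@]2(C)CCCC(C)(C)[C@@H]2CC1 | intermediate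
27 | (2R,3E,5E)-2,6-dimethyl-8-[(4aS,8aS)-2,5,5,8a-tetramethyl-3,4,4a,5,6,7,8,8a-octahydronaphthalen-1-yl]octa-3,5-dienal (formed in the flask) | CC1=C(CC/C(C)=C/C=C/[C@@H](C)C=O)[C@@]2(C)CCCC(C)(C)[C@@H]2CC1 | intermediate
28 | (2R,3E,5E)-2,6-dimethyl-8-[(4aS,8aS)-2,5,5,8a-tetramethyl-3,4,4a,5,6,7,8,8a-octahydronaphthalen-1-yl]octa-3,5-dienoic acid | CC1=C(CC/C(C)=C/C=C/[C@@H](C)C(=O)O)[C@@]2(C)CCCC(C)(C)[C@@H]2CC1 | target

**Count**
Total steps: 17. Longest linear sequence: 14 (steps 1–11, then 15–17); steps 12–14 make the side-chain iodide.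

**Steps most likely to fail**

Step 7 (proposed new method). What may go wrong: the tethered iodide may alkylate the unsubstituted para carbon C6, after which the ring re-aromatises to a tetralinol; or the chiral cation may discriminate the two faces of the phenolate poorly. The fallback uses known chemistry in which C6 and C7 are already sp3, so the regiochemistry is inherent, and obtains the single enantiomer by resolution. It sets out from 9 and comes back at 15. O-Methylation of the phenol (MeI, K2CO3, acetone) gives 4-(3-methoxy-2,4-dimethylphenyl)-4-methylpentan-1-ol F1. Birch reduction (Li, NH3, t-BuOH, THF, −78 to −33 °C) followed by hydrolysis of the enol ether with conjugation (aq. HCl, THF) gives 3-(5-hydroxy-2-methylpentan-2-yl)-2,6-dimethylcyclohex-2-en-1-one F2. Appel iodination gives 3-(5-iodo-2-methylpentan-2-yl)-2,6-dimethylcyclohex-2-en-1-one F3. KOt-Bu in t-BuOH/THF forms the extended dienolate, whose α-carbon C10 displaces the iodide (deconjugative α-alkylation) to give racemic 2,5,5,8a-tetramethyl-3,5,6,7,8,8a-hexahydronaphthalen-1(2H)-one F4. Hydrogenation as in step 8 gives racemic trans-2,5,5,8a-tetramethyloctahydronaphthalen-1(2H)-one F5. Triflation as in step 9 gives racemic trans-2,5,5,8a-tetramethyl-3,4,4a,5,6,7,8,8a-octahydronaphthalen-1-yl trifluoromethanesulfonate F6, and preparative chromatography on a chiral stationary phase delivers 15.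

Step 10. What may go wrong: oxidative addition and transmetalation at the tetrasubstituted triflate next to quaternary C10 may be too slow, so that β-hydride elimination or protodemetalation of the alkylzinc takes over. The fallback replaces the sp2–sp3 coupling by one-carbon carbonylation and an allylic SN2 alkylation; it sets out from 15 and comes back at 18. Pd-catalysed methoxycarbonylation (Pd(OAc)2, dppp, CO, MeOH, Et3N, DMF) gives methyl (4aS,8aS)-2,5,5,8a-tetramethyl-3,4,4a,5,6,7,8,8a-octahydronaphthalene-1-carboxylate F7. DIBAL-H reduction gives [(4aS,8aS)-2,5,5,8a-tetramethyl-3,4,4a,5,6,7,8,8a-octahydronaphthalen-1-yl]methanol F8. CBr4/PPh3 gives (4aS,8aS)-1-(bromomethyl)-2,5,5,8a-tetramethyl-3,4,4a,5,6,7,8,8a-octahydronaphthalene F9. Alkylation of lithiated 1-(trimethylsilyl)propyne (n-BuLi, THF, −78 °C) with this primary allylic bromide gives 18.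

Step 8. What may go wrong: poor facial selectivity at C5 on the nearly flat dienone, with hydrogen delivered syn to the C10 methyl and formation of the cis-decalone. The fallback sets C5 by protonation of a dienolate dianion instead of by surface hydrogenation; it sets out from 12 and comes back at 13. Li in NH3/THF with one equivalent of t-BuOH at −78 °C effects 1,6-reduction, in which the δ-carbon C5 should be protonated to the trans ring fusion. NH4Cl quench and equilibration give (4aS,8aS)-2,5,5,8a-tetramethyl-4a,5,6,7,8,8a-hexahydronaphthalen-1(4H)-one F10, and hydrogenation (H2, Pd/C) of the remote C7=C8 bond then gives 13.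

**Further compounds**
F1 | step 7 | 4-(3-methoxy-2,4-dimethylphenyl)-4-methylpentan-1-ol | COc1c(C)ccc(C(C)(C)CCCO)c1C
F2 | step 7 | 3-(5-hydroxy-2-methylpentan-2-yl)-2,6-dimethylcyclohex-2-en-1-one | CC1CCC(C(C)(C)CCCO)=C(C)C1=O
F3 | step 7 | 3-(5-iodo-2-methylpentan-2-yl)-2,6-dimethylcyclohex-2-en-1-one | CC1CCC(C(C)(C)CCCI)=C(C)C1=O
F4 | step 7 | racemic 2,5,5,8a-tetramethyl-3,5,6,7,8,8a-hexahydronaphthalen-1(2H)-one | CC1CC=C2C(C)(C)CCCC2(C)C1=O
F5 | step 7 | racemic trans-2,5,5,8a-tetramethyloctahydronaphthalen-1(2H)-one | CC1CCC2C(C)(C)CCCC2(C)C1=O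
F6 | step 7 | racemic trans-2,5,5,8a-tetramethyl-3,4,4a,5,6,7,8,8a-octahydronaphthalen-1-yl trifluoromethanesulfonate | CC1=C(OS(=O)(=O)C(F)(F)F)C2(C)CCCC(C)(C)C2CC1
F7 | step 10 | methyl (4aS,8aS)-2,5,5,8a-tetramethyl-3,4,4a,5,6,7,8,8a-octahydronaphthalene-1-carboxylate | CC1=C(C(=O)OC)[C@@]2(C)CCCC(C)(C)[C@@H]2CC1
F8 | step 10 | [(4aS,8aS)-2,5,5,8a-tetramethyl-3,4,4a,5,6,7,8,8a-octahydronaphthalen-1-yl]methanol | CC1=C(CO)[C@@]2(C)CCCC(C)(C)[C@@H]2CC1
F9 | step 10 | (4aS,8aS)-1-(bromomethyl)-2,5,5,8a-tetramethyl-3,4,4a,5,6,7,8,8a-octahydronaphthalene | CC1=C(CBr)[C@@]2(C)CCCC(C)(C)[C@@H]2CC1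
F10 | step 8 | (4aS,8aS)-2,5,5,8a-tetramethyl-4a,5,6,7,8,8a-hexahydronaphthalen-1(4H)-one | CC1=CC[C@H]2C(C)(C)CCC[C@]2(C)C1=O
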